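Sunday's flask held 1.26 times the free base of Monday's, yet at 120 s, the time asked, it shows 16% of the electrophile left against Monday's 14%, a gap of 2 percentage points, which two readings scattering by 1.5 points each can give, so I read no hold of base on the rate between these two charges.

| setting | Monday's | Sunday's | epsilon | gamma |
|---|---|---|---|---|
| electrophile | 18 mM | 18 mM | 18 mM | 18 mM |
| nucleophile | 54 mM | 54 mM | 54.0 mM | 54.0 mM |
| free base | 39 mM | 49 mM | 35.0 mM | 27.0 mM |
| protic impurity | 3.6 mM | 3.6 mM | 3.60 mM | 3.60 mM |
| remark | run made earlier | run made earlier |  |  |
| time |  |  | 2.0 min | 2.0 min |

| run | time / s | electrophile / % | product / % |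
|---|---|---|---|
| Monday's | 15.0 | 73 | 18 |
| Monday's | 30.0 | 59 | 36 |
| Monday's | 50.0 | 45 | 51 |
| Monday's | 60.0 | 38 | 55 |
| Monday's | 80.0 | 27 | 64 |
| Monday's | 90.0 | 24 | 65 |
| Monday's | 120 | 14 | 75 |
| Sunday's | 15.0 | 77 | 19 |
| Sunday's | 30.0 | 60 | 34 |
| Sunday's | 50.0 | 45 | 49 |
| Sunday's | 60.0 | 37 | 55 |
| Sunday's | 80.0 | 29 | 66 |
| Sunday's | 90.0 | 27 | 63 |
| Sunday's | 120 | 16 | 73 |

(standard deviation of a reading: 1.5 percentage points)

1. part of the electrophile that has reacted at the end, epsilon
2. part of the electrophile that has reacted at the end, gamma
3. what raising the concentration of free base from its lowest to its highest value here does to the part of the electrophile that has reacted (changes below 5 percentage points count as none) (no change / it falls / it rises)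

- the numbers in the tables scatter by 1.5 percentage points (one standard deviation)

Epsilon and gamma charge less base than either run, so the reading has to be stretched. I assume that base catches at once whatever the reaction sets free, one base per electrophile; gamma, with less base than epsilon, still holds 1.50 base per electrophile charged, more than the one it needs, so I expect the nucleophile to stay free and both flasks to follow the runs.

My first way is the mean reading at the asked time, 15.0% left, hence 85.0% reacted. I carry it, pseudo-first-order fashion with the time held, as λ = 0.0351 mM⁻¹, the natural logarithm of charged over left per mM of nucleophile charged.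

My second way carries the mean at 15.0 s, 75.0% left, forward at constant rate, which gives 90.0% reacted, and the two part. The second way cheats: in the mean of the two runs the gap between electrophile lost and product found stands at 6.50% after 15.0 s and at 11.0% after 120 s, so it opens faster in the first 15.0 s than in the 1.75 min that follow, which add 4.5 points, and constant rate multiplies that quick loss onward. I commit to the first way for both flasks, with no change from base.

The forecast gives 85% for epsilon and 85% for gamma, with gamma's range from 70% to 88%, and no change, holding “so the rate is zero-order in base over that range”.

The flask gives 83.8% for epsilon and 83.7% for gamma, no change, the change across the base range being 0.059 points.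

    free base ⇌ dormant form (K = 0.300, k = 0.00280 s⁻¹)
    acid set free + free base ⇌ salt of the base, settled at all times (K = 27000 M⁻¹)
    nucleophile + acid set free ⇌ protonated nucleophile, settled at all times (K = 350 M⁻¹)
    crystals ⇌ acid set free, rate k4*(cs4 - [acid set free]) while solid is left; crystals form when [acid set free] > cs4 (solubility = 13.0 mM, k = 0.480 s⁻¹)
    electrophile + nucleophile → acid set free + product (k = 0.300 M⁻¹ s⁻¹)
    electrophile + protic impurity → quenched substrate (k = 0.720 M⁻¹ s⁻¹)

Gamma still has 41.8% of its charged free base free at 2.00 min, and its 16% of electrophile left gives back λ = 0.0336 mM⁻¹ against my 0.0351 mM⁻¹. Less nucleophile turns the number: epsilon's answer has moved by 5 points at 45.7 mM of nucleophile, and for the neighbour of gamma with 14 mM of nucleophile λ reckons 38.8% reacted, where that flask reaches 43.2%.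

All runs are simulated for an exercise; noise was put on by code.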